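**Retrosynthetic overview**

- The target is reached from the 5-hydroxy-bicyclo[3.2.1]oct-2-en-4-one 18 by four functional-group steps: O-methylation at C5, unmasking of the C8 ketone, hydride delivery to C4 from the C8 face, and acetylation.
- The strategy rests on C5, the tertiary ether bridgehead that lies between oxygenated C4 and the C8 carbonyl. This is an α-ketol retron: returning C6 from C5 to C4 opens the cyclopentane ring C1–C8–C5–C6–C7 and gives the bridgehead α-ketol 17 of a bicyclo[2.2.2]octenone.
- The bicyclo[2.2.2]octenone (bonds C4–C6 and C1–C7) comes from an endo Diels–Alder reaction of masked o-benzoquinone 15 with (E)-isoelemicin 14. The bridgehead oxygen carries a camphanoyl group that serves as protecting group and resolving auxiliary.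
- Phenol 11 is built from 2,3-dihydroxy-4-methoxybenzaldehyde by 3-O-allylation, Dakin-type oxidation, O-methylation and a para-Claisen shift; 14 comes from a Suzuki coupling.
- Ring order: the six-membered rings of the bicyclo[2.2.2]octene form first (cycloaddition); the cyclopentane ring forms last, by the 1,2-bridge shift.

Key step: step 10

Remark: the labels C1–C8 in the overview and the Why lines are the target's ring atoms (C1 allyl bridgehead, C2=C3, C4, C5 methoxy bridgehead, C6 aryl, C7 methyl, C8 bridge carbon) and follow each atom through the skeletal shift; the bicyclo[3.2.1] names use the same locants, whereas the names of the bicyclo[2.2.2]octenones 16 and 17 carry systematic locants, in which C1, C2, C3, C4, C5, C6, C7 and C8 are the target atoms C4, C5, C8, C1, C2, C3, C6 and C7.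

**Route**

Step 1
Reactants: 1 2,3-dihydroxy-4-methoxybenzaldehyde; 2 allyl bromide
Product: 3 3-(allyloxy)-2-hydroxy-4-methoxybenzaldehyde
Conditions: NaH (2.2 equiv), DMSO, 20 °C; then 2 (1.0 equiv), 20 °C
Reagents that add atoms: none
Why: In the dianion the 3-phenoxide, which is neither conjugated with nor chelated by the aldehyde, is the more nucleophilic oxygen, so one equivalent of allyl bromide should give Williamson O-allylation at O3 only.

Step 2
Reactants: 3 3-(allyloxy)-2-hydroxy-4-methoxybenzaldehyde
Product: 4 3-(allyloxy)-4-methoxy-2-(methoxymethoxy)benzaldehyde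
Conditions: MOMCl, iPr2NEt, CH2Cl2, 0 °C to rt
Reagents that add atoms: chloromethyl methyl ether, COCCl
Why: Williamson-type acetal formation on the remaining chelated 2-OH; the methoxymethyl group cannot migrate and should survive the later peracid, base and heat.

Step 3
Reactants: 4 3-(allyloxy)-4-methoxy-2-(methoxymethoxy)benzaldehyde
Product: 6 3-(allyloxy)-4-methoxy-2-(methoxymethoxy)phenol, via aryl formate 5 (not isolated)
Conditions: mCPBA, CH2Cl2, 0 °C to rt; then Et3N (cat.), MeOH, rt
Reagents that add atoms: 3-chloroperbenzoic acid, O=C(OO)c1cccc(Cl)c1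
Why: Baeyer–Villiger (Dakin-type) oxidation of the electron-rich trioxygenated benzaldehyde, in which aryl migration should be much faster than epoxidation of the monosubstituted allyl alkene, followed by amine-catalysed methanolysis of the labile aryl formate.

Step 4
Reactants: 6 3-(allyloxy)-4-methoxy-2-(methoxymethoxy)phenol
Product: 7 2-(allyloxy)-1,4-dimethoxy-3-(methoxymethoxy)benzene
Conditions: MeI, K2CO3, acetone, reflux
Reagents that add atoms: iodomethane, CI
Why: Williamson methylation of the only free phenol.

Step 5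
Reactants: 7 2-(allyloxy)-1,4-dimethoxy-3-(methoxymethoxy)benzene
Product: 8 4-allyl-3,6-dimethoxy-2-(methoxymethoxy)phenol
Conditions: N,N-diethylaniline, 200 °C, sealed tube
Reagents that add atoms: none
Why: Aromatic para-Claisen rearrangement: both ortho positions of the allyl ether carry oxygen substituents, so the ortho-dienone from the first [3,3] shift cannot tautomerise and a Cope shift should carry the allyl group to the free para carbon, which frees the oxygen that will bear the auxiliary.

Step 6
Reactants: 8 4-allyl-3,6-dimethoxy-2-(methoxymethoxy)phenol; 9 (1S)-(−)-camphanic chloride [(1S,4R)-4,7,7-trimethyl-3-oxo-2-oxabicyclo[2.2.1]heptane-1-carbonyl chloride]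
Product: 10 4-allyl-3,6-dimethoxy-2-(methoxymethoxy)phenyl (1S,4R)-camphanate
Conditions: Et3N, 4-dimethylaminopyridine (DMAP, cat.), CH2Cl2, 0 °C to rt
Reagents that add atoms: none
Why: DMAP-catalysed acylation of the freed phenol with a non-enolisable chiral acid chloride, which installs the bridgehead-oxygen protecting group and the resolving auxiliary in one operation.

Step 7
Reactants: 10 4-allyl-3,6-dimethoxy-2-(methoxymethoxy)phenyl (1S,4R)-camphanate
Product: 11 4-allyl-2-hydroxy-3,6-dimethoxyphenyl (1S,4R)-camphanate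
Conditions: ZnBr2, n-PrSH, CH2Cl2, 0 °C, short reaction time
Reagents that add atoms: none
Why: Lewis acid/thiol cleavage of the aryl methoxymethyl acetal, with the thiol capturing the methoxymethyl cation before it can alkylate the electron-rich ring, under non-basic cold conditions that should leave the bulky neighbouring ester in place without acyl migration.

Step 8
Reactants: 12 5-bromo-1,2,3-trimethoxybenzene; 13 (E)-prop-1-enylboronic acid
Product: 14 (E)-isoelemicin [1,2,3-trimethoxy-5-((E)-prop-1-enyl)benzene]
Conditions: Pd(PPh3)4 (3 mol %), K2CO3, dioxane/H2O, 90 °C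
Reagents that add atoms: none
Why: Suzuki–Miyaura cross-coupling at zerovalent palladium proceeds with retention of the alkene geometry of the boronic acid, so the (E)-propenyl arene should be obtained free of the geometric isomer.

Step 9
Reactants: 11 4-allyl-2-hydroxy-3,6-dimethoxyphenyl (1S,4R)-camphanate; 14 (E)-isoelemicin
Product: 16 (1S,4S,7R,8S)-4-allyl-3,3,6-trimethoxy-8-methyl-2-oxo-7-(3,4,5-trimethoxyphenyl)bicyclo[2.2.2]oct-5-en-1-yl (1S,4R)-camphanate (aryl syn to the alkene bridge; methyl anti), via masked o-benzoquinone 15 (not isolated)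
Conditions: PhI(OAc)2 (1.1 equiv), MeOH, 0 °C; evaporate; 14 (4 equiv), toluene, 100 °C, sealed tube; separation of the two diastereomeric cycloadducts by chromatography and crystallisation
Reagents that add atoms: methanol, CO
Why: Oxidative dearomatisation by trivalent iodine adds methanol at the methoxy-bearing ortho carbon to give the 6,6-dimethoxycyclohexa-2,4-dienone, whose Diels–Alder reaction with the electron-rich (E)-alkene should follow the usual regiochemistry of masked o-benzoquinones (the nucleophilic CH(Me) carbon bonds to the allyl-bearing δ-terminus, the future C1, and the benzylic carbon to the acyloxy-bearing terminus, the future C4) and the endo mode (aryl under the diene, hence syn to the new alkene bridge, the E geometry placing methyl anti), setting C1, C4, C6 and C7 in one relative sense; the remote auxiliary is not expected to bias the diene face, so the diastereomer with the mirror-image bicyclic core should form alongside and is removed at this stage, the absolute configuration of 16 being assigned by X-ray analysis against the known camphanoyl centres.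

Step 10
Reactants: 16 cycloadduct camphanate
Product: 18 (1S,5S,6R,7S)-1-allyl-5-hydroxy-3,8,8-trimethoxy-7-methyl-6-(3,4,5-trimethoxyphenyl)bicyclo[3.2.1]oct-2-en-4-one (aryl endo; methyl exo), via bridgehead α-ketol 17 (not isolated)
Conditions: K2CO3 (0.5 equiv), MeOH, rt to 45 °C
Reagents that add atoms: none
Why: Methoxide transesterifies the camphanate (the neighbouring ketone makes the tertiary alkoxide a good leaving group) and releases the C4 alkoxide of 17, which reforms a C4=O bond while the C4–C6 σ-bond shifts suprafacially to the adjacent C5 carbonyl carbon; this is the α-ketol (acyloin) rearrangement known for bridgehead-hydroxy bicyclo[2.2.2]octenones from masked o-benzoquinone cycloadducts. The cyclopentane ring C1–C8–C5–C6–C7 closes by this 1,2-shift of a ring bond, which excises C4 from the six-membered ring C1–C8–C5–C4–C6–C7, and not by cyclisation of an open chain, while the ring C1–C2–C3–C4–C5–C8 becomes the cyclohexenone. The new stereocentre C5 is fixed by the bicyclic frame, because C6 can reach the C5 carbonyl only from the face on which it is already held. C6 migrates with retention, so the aryl group syn to C2=C3 and the anti methyl group become endo aryl and exo methyl. The step needs C6 rather than the vinylic C3 to migrate and the equilibrium to lie on the product side; both should be secured thermodynamically, since only C6 migration leaves C4=O conjugated with the C2=C3 enol ether (an α-methoxy enone), C3 migration would give a non-conjugated ketone, and the shift is reversible under these conditions.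

Step 11
Reactants: 18 5-hydroxy-bicyclo[3.2.1]oct-2-en-4-one ketal
Product: 19 (1S,5S,6R,7S)-1-allyl-3,5,8,8-tetramethoxy-7-methyl-6-(3,4,5-trimethoxyphenyl)bicyclo[3.2.1]oct-2-en-4-one
Conditions: NaH, MeI, THF/DMF, 0 °C
Reagents that add atoms: iodomethane, CI
Why: Williamson methylation of the tertiary C5 alkoxide, the same alkoxide through which step 10 equilibrates and which therefore sits in the preferred [3.2.1] frame; neither carbonyl-flanking carbon bears hydrogen, so O-alkylation should be the only productive path.

Step 12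
Reactants: 19 C5 methyl ether, C8 dimethyl ketal
Product: 20 (1S,5R,6R,7S)-1-allyl-3,5-dimethoxy-7-methyl-6-(3,4,5-trimethoxyphenyl)bicyclo[3.2.1]oct-2-ene-4,8-dione
Conditions: TFA/H2O (9:1), CH2Cl2, 0 °C to rt
Reagents that add atoms: water, O
Why: Acid-catalysed ketal hydrolysis, done at the stage where the C2=C3 enol ether is deactivated towards protonation by conjugation with C4=O, so that the bridging dimethyl ketal should be the group that hydrolyses.

Step 13
Reactants: 20 4,8-dione
Product: 21 (1S,4R,5S,6R,7S)-1-allyl-4-hydroxy-3,5-dimethoxy-7-methyl-6-(3,4,5-trimethoxyphenyl)bicyclo[3.2.1]oct-2-en-8-one (C4 hydroxyl syn to the C6–C7 bridge)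
Conditions: NaBH4 (0.5 equiv), CeCl3·7H2O, MeOH, −78 °C
Reagents that add atoms: none
Why: Luche 1,2-reduction, which favours the conjugated C4 carbonyl over the doubly α-quaternary C8 bridge ketone (expected to be partly masked as its hemiketal in the cerium-containing methanol); hydride should arrive on the C4 face turned towards the trigonal C8 because the other face is covered by the endo aryl group on C6, which sets 4R.

Step 14
Reactants: 21 C4 allylic alcohol
Product: 22 (1S,4R,5S,6R,7S)-1-allyl-3,5-dimethoxy-7-methyl-8-oxo-6-(3,4,5-trimethoxyphenyl)bicyclo[3.2.1]oct-2-en-4-yl acetate (target, CNP0181407.1)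
Conditions: Ac2O, pyridine, DMAP (cat.), CH2Cl2, rt
Reagents that add atoms: acetic anhydride, CC(=O)OC(C)=O
Why: DMAP-catalysed acetylation of the secondary allylic alcohol; the resulting β-acetoxy ketone cannot eliminate because C5 carries no hydrogen.

**Compound list**

1 | 2,3-dihydroxy-4-methoxybenzaldehyde | COc1ccc(C=O)c(O)c1O | starting material
2 | allyl bromide | C=CCBr | starting material
3 | 3-(allyloxy)-2-hydroxy-4-methoxybenzaldehyde | COc1ccc(C=O)c(O)c1OCC=C | intermediate
4 | 3-(allyloxy)-4-methoxy-2-(methoxymethoxy)benzaldehyde | COc1ccc(C=O)c(OCOC)c1OCC=C | intermediate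
5 | 3-(allyloxy)-4-methoxy-2-(methoxymethoxy)phenyl formate | COc1ccc(OC=O)c(OCOC)c1OCC=C | intermediate (not isolated)
6 | 3-(allyloxy)-4-methoxy-2-(methoxymethoxy)phenol | COc1ccc(O)c(OCOC)c1OCC=C | intermediate
7 | 2-(allyloxy)-1,4-dimethoxy-3-(methoxymethoxy)benzene | COc1ccc(OC)c(OCOC)c1OCC=C | intermediate
8 | 4-allyl-3,6-dimethoxy-2-(methoxymethoxy)phenol | C=CCc1cc(OC)c(O)c(OCOC)c1OC | intermediate
9 | (1S)-(−)-camphanic chloride, (1S,4R) | O=C(Cl)[C@@]12CC[C@@](C)(C(=O)O1)C2(C)C | starting material
10 | 4-allyl-3,6-dimethoxy-2-(methoxymethoxy)phenyl (1S,4R)-camphanate | C=CCc1cc(OC)c(OC(=O)[C@@]23CC[C@@](C)(C(=O)O2)C3(C)C)c(OCOC)c1OC | intermediate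
11 | 4-allyl-2-hydroxy-3,6-dimethoxyphenyl (1S,4R)-camphanate | C=CCc1cc(OC)c(OC(=O)[C@@]23CC[C@@](C)(C(=O)O2)C3(C)C)c(O)c1OC | intermediate
12 | 5-bromo-1,2,3-trimethoxybenzene | COc1cc(Br)cc(OC)c1OC | starting material
13 | (E)-prop-1-enylboronic acid | C/C=C/B(O)O | starting material
14 | (E)-isoelemicin | COc1cc(/C=C/C)cc(OC)c1OC | intermediate
15 | 4-allyl-2,5,5-trimethoxy-6-oxocyclohexa-1,3-dien-1-yl (1S,4R)-camphanate (masked o-benzoquinone) | C=CCC1=CC(OC)=C(OC(=O)[C@@]23CC[C@@](C)(C(=O)O2)C3(C)C)C(=O)C1(OC)OC | intermediate (not isolated)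
16 | (1S,4S,7R,8S)-4-allyl-3,3,6-trimethoxy-8-methyl-2-oxo-7-(3,4,5-trimethoxyphenyl)bicyclo[2.2.2]oct-5-en-1-yl (1S,4R)-camphanate | C=CC[C@]12C=C(OC)[C@](OC(=O)[C@@]34CC[C@@](C)(C(=O)O3)C4(C)C)(C(=O)C1(OC)OC)[C@@H](c1cc(OC)c(OC)c(OC)c1)[C@@H]2C | intermediate
17 | (1S,4S,7R,8S)-4-allyl-1-hydroxy-3,3,6-trimethoxy-8-methyl-7-(3,4,5-trimethoxyphenyl)bicyclo[2.2.2]oct-5-en-2-one (bridgehead α-ketol) | C=CC[C@]12C=C(OC)[C@](O)(C(=O)C1(OC)OC)[C@@H](c1cc(OC)c(OC)c(OC)c1)[C@@H]2C | intermediate (not isolated)
18 | (1S,5S,6R,7S)-1-allyl-5-hydroxy-3,8,8-trimethoxy-7-methyl-6-(3,4,5-trimethoxyphenyl)bicyclo[3.2.1]oct-2-en-4-one | C=CC[C@]12C=C(OC)C(=O)[C@](O)(C1(OC)OC)[C@@H](c1cc(OC)c(OC)c(OC)c1)[C@@H]2C | intermediate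
19 | (1S,5S,6R,7S)-1-allyl-3,5,8,8-tetramethoxy-7-methyl-6-(3,4,5-trimethoxyphenyl)bicyclo[3.2.1]oct-2-en-4-one | C=CC[C@]12C=C(OC)C(=O)[C@](OC)(C1(OC)OC)[C@@H](c1cc(OC)c(OC)c(OC)c1)[C@@H]2C | intermediate
20 | (1S,5R,6R,7S)-1-allyl-3,5-dimethoxy-7-methyl-6-(3,4,5-trimethoxyphenyl)bicyclo[3.2.1]oct-2-ene-4,8-dione | C=CC[C@]12C=C(OC)C(=O)[C@](OC)(C1=O)[C@@H](c1cc(OC)c(OC)c(OC)c1)[C@@H]2C | intermediate
21 | (1S,4R,5S,6R,7S)-1-allyl-4-hydroxy-3,5-dimethoxy-7-methyl-6-(3,4,5-trimethoxyphenyl)bicyclo[3.2.1]oct-2-en-8-one | C=CC[C@]12C=C(OC)[C@@H](O)[C@](OC)(C1=O)[C@@H](c1cc(OC)c(OC)c(OC)c1)[C@@H]2C | intermediate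
22 | (1S,4R,5S,6R,7S)-1-allyl-3,5-dimethoxy-7-methyl-8-oxo-6-(3,4,5-trimethoxyphenyl)bicyclo[3.2.1]oct-2-en-4-yl acetate | C=CC[C@]12C=C(OC)[C@@H](OC(C)=O)[C@](OC)(C1=O)[C@@H](c1cc(OC)c(OC)c(OC)c1)[C@@H]2C | target

**Step count**

Total step count: 14. Longest linear sequence: 13 steps (steps 1–7 and 9–14); step 8 is a one-step side branch.

**Steps most likely to fail**

Step 9. The cycloaddition forms two bonds to fully substituted diene termini and may be slow, so decay of the masked o-benzoquinone (self-dimerisation, loss of the enol ester) could outpace it, the more so with the bulky camphanoyloxy group at the reacting terminus; the two diastereomers may also fail to separate. The fallback sets out from 8 and returns at 18: the auxiliary is replaced by the small acetyl group and the resolution is moved to chromatography on a chiral stationary phase. Compound 8 is acetylated (Ac2O, pyridine, DMAP) to 4-allyl-3,6-dimethoxy-2-(methoxymethoxy)phenyl acetate F1, and the acetal is cleaved (ZnBr2, n-PrSH, CH2Cl2, 0 °C) to 4-allyl-2-hydroxy-3,6-dimethoxyphenyl acetate F2. Oxidation with PhI(OAc)2 in MeOH should give 4-allyl-2,5,5-trimethoxy-6-oxocyclohexa-1,3-dien-1-yl acetate F3, and cycloaddition with 14 the racemic bridgehead acetate, that is (1S,4S,7R,8S)-4-allyl-3,3,6-trimethoxy-8-methyl-2-oxo-7-(3,4,5-trimethoxyphenyl)bicyclo[2.2.2]oct-5-en-1-yl acetate F4 together with its (1R,4R,7S,8R) mirror image F5. Preparative HPLC on an amylose tris(3,5-dimethylphenylcarbamate) phase isolates F4, and K2CO3 in MeOH should convert it through 17 into 18.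

Step 10. Methanolysis of the hindered tertiary ester may be slow and force harsher base, under which attack of methoxide on the keto-ketal (cleavage of C5–C8) or migration of the vinylic C3 in place of C6 could compete. The fallback sets out from 16 and returns at 18: ester cleavage is separated from the skeletal shift, and the free-alkoxide pathway is replaced by a neutral chelate pathway. Compound 16 is methanolysed at −20 °C with catalytic NaOMe and quenched with AcOH so that α-ketol 17 is isolated; 17 is then heated with Al(OiPr)3 in toluene at 80 °C, where the five-membered aluminium chelate of the α-ketol should undergo the same C6 shift without any nucleophilic alkoxide in solution. New compounds on this path: none F0.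

Step 13. Hydride may also attack the strained C8 bridge carbonyl, or reach C4 from the wrong face. The fallback sets out from 20 and returns at 22: chemoselective reduction is replaced by full reduction, selective acylation and reoxidation. Both carbonyl groups are reduced with excess NaBH4 and CeCl3·7H2O in MeOH at 0 °C to 1-allyl-3,5-dimethoxy-7-methyl-6-(3,4,5-trimethoxyphenyl)bicyclo[3.2.1]oct-2-ene-4,8-diol (C4 hydroxyl as in 21; C8 hydroxyl expected syn to the C6–C7 bridge, its configuration being immaterial) F6. The allylic C4 hydroxyl is then acetylated selectively (Ac2O, pyridine, 0 °C, no DMAP; the C8 hydroxyl lies between two quaternary carbons) to 1-allyl-8-hydroxy-3,5-dimethoxy-7-methyl-6-(3,4,5-trimethoxyphenyl)bicyclo[3.2.1]oct-2-en-4-yl acetate F7, and Dess–Martin periodinane in CH2Cl2 reoxidises C8 to give 22.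

**Further compounds**

F1 | step 9 | 4-allyl-3,6-dimethoxy-2-(methoxymethoxy)phenyl acetate | C=CCc1cc(OC)c(OC(C)=O)c(OCOC)c1OC
F2 | step 9 | 4-allyl-2-hydroxy-3,6-dimethoxyphenyl acetate | C=CCc1cc(OC)c(OC(C)=O)c(O)c1OC
F3 | step 9 | 4-allyl-2,5,5-trimethoxy-6-oxocyclohexa-1,3-dien-1-yl acetate | C=CCC1=CC(OC)=C(OC(C)=O)C(=O)C1(OC)OC
F4 | step 9 | (1S,4S,7R,8S)-4-allyl-3,3,6-trimethoxy-8-methyl-2-oxo-7-(3,4,5-trimethoxyphenyl)bicyclo[2.2.2]oct-5-en-1-yl acetate | C=CC[C@]12C=C(OC)[C@](OC(C)=O)(C(=O)C1(OC)OC)[C@@H](c1cc(OC)c(OC)c(OC)c1)[C@@H]2C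
F5 | step 9 | (1R,4R,7S,8R)-4-allyl-3,3,6-trimethoxy-8-methyl-2-oxo-7-(3,4,5-trimethoxyphenyl)bicyclo[2.2.2]oct-5-en-1-yl acetate | C=CC[C@@]12C=C(OC)[C@@](OC(C)=O)(C(=O)C1(OC)OC)[C@H](c1cc(OC)c(OC)c(OC)c1)[C@H]2C
F0 | step 10 | none | none
F6 | step 13 | 1-allyl-3,5-dimethoxy-7-methyl-6-(3,4,5-trimethoxyphenyl)bicyclo[3.2.1]oct-2-ene-4,8-diol (ring stereocentres as in 21; 8-hydroxyl syn to the C6–C7 bridge) | C=CC[C@]12C=C(OC)[C@@H](O)[C@](OC)([C@H]1O)[C@@H](c1cc(OC)c(OC)c(OC)c1)[C@@H]2C
F7 | step 13 | 1-allyl-8-hydroxy-3,5-dimethoxy-7-methyl-6-(3,4,5-trimethoxyphenyl)bicyclo[3.2.1]oct-2-en-4-yl acetate (ring stereocentres as in 22; 8-hydroxyl syn to the C6–C7 bridge) | C=CC[C@]12C=C(OC)[C@@H](OC(C)=O)[C@](OC)([C@H]1O)[C@@H](c1cc(OC)c(OC)c(OC)c1)[C@@H]2C
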